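The route rests on reading C-2 of the propane-1,3-diol core (the methine carrying the acyloxymethyl and cinnamyl groups) as the α-carbon of an acrylate-derived enolate: its allylic CH2 is the acrylate β-carbon and the CH2O carbon the carboxyl carbon. In one operation an (E)-2-(3,4-dimethoxyphenyl)vinyl magnesium/copper reagent adds to a chiral N-acryloyl oxazolidinone and the chelated magnesium (Z)-enolate is trapped by 4-methoxybenzaldehyde, forming the bond from that methine to the 4-methoxyphenyl carbinol carbon with anti stereocontrol. The precursors are simply an alkenyl iodide, the acryloyl imide and anisaldehyde. Reduction, primary-selective esterification with a silyl-protected (Z)-2-(hydroxymethyl)but-2-enoic acid and desilylation complete the synthesis.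

Key step: step 3

Assumption: the chelated magnesium enolate of the (S)-4-benzyl imide is taken to react on the face opposite the benzyl group (the sense of its enolate alkylations) and to give the anti adduct. If the opposite face reacted, the (R)-auxiliary would be used with nothing else changed.

Step 1
Reactants: 1 (S)-4-benzyl-1,3-oxazolidin-2-one; 2 acryloyl chloride
Product: 3 (S)-3-acryloyl-4-benzyl-1,3-oxazolidin-2-one
Conditions: Et3N, LiCl, THF, −20 °C → rt
Reagents that add atoms: none
Why: Lithium chloride/amine-mediated N-acylation of the oxazolidinone should give the imide under mild conditions that limit acrylate polymerisation, and the C-4 stereocentre is not touched.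

Step 2
Reactants: 4 (E)-3-(3,4-dimethoxyphenyl)prop-2-enoic acid
Product: 5 4-[(E)-2-iodoethenyl]-1,2-dimethoxybenzene
Conditions: NIS, Et3N (10 mol%), CH2Cl2, rt, dark
Reagents that add atoms: N-iodosuccinimide, O=C1CCC(=O)N1I
Why: Hunsdiecker-type halodecarboxylation of an electron-rich cinnamic acid should give the β-iodostyrene, loss of CO2 from the benzylic cation/β-lactone intermediate leading to the more stable (E)-alkene.

Step 3
Reactants: 3 (S)-3-acryloyl-4-benzyl-1,3-oxazolidin-2-one; 5 4-[(E)-2-iodoethenyl]-1,2-dimethoxybenzene; 6 4-methoxybenzaldehyde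
Product: 10 (4S)-4-benzyl-3-[(2R,4E)-5-(3,4-dimethoxyphenyl)-2-[(S)-hydroxy(4-methoxyphenyl)methyl]pent-4-enoyl]-1,3-oxazolidin-2-one, via alkenylmagnesium chloride 7 (not isolated), via chloromagnesium Z-enolate 8 (not isolated), via TMS ether 9 (not isolated)
Conditions: 5, i-PrMgCl·LiCl, THF, 0 °C; CuBr·SMe2 (20 mol%), −78 °C; 3 (slow addition); then 6, TMSCl, −78 °C → rt; 1 M HCl, THF, 0 °C
Reagents that add atoms: none
Why: Proposed new method: iodine–magnesium exchange should give (E)-alkenylmagnesium chloride 7 with retention, copper-catalysed 1,4-addition to the s-cis chelated acryloyl imide should give the chelated chloromagnesium (Z)-enolate 8, and 8 should add reversibly to the magnesium-bound aldehyde, silylation of the aldolate by TMSCl draining the equilibrium towards 9 (a three-component conjugate addition–aldol). The closest known reaction types are the organocopper conjugate addition–enolate trapping of N-enoyl oxazolidinones and the magnesium halide-catalysed, silyl-trapped anti-aldol of N-acyloxazolidinones with aromatic aldehydes; new is that the halomagnesium enolate of the latter is reached by carbometalation of the acryloyl imide instead of soft enolisation. No ring is closed. C-2 of the acyl chain should become (R) because the aldehyde reaches the chelated enolate from the face opposite the C-4 benzyl group of the auxiliary, and the carbinol carbon (S) because a boat-like transition state on magnesium gives the anti adduct. The step needs 1,4- over 1,2-addition (copper and chelation), no Michael oligomerisation of 3 (slow addition at −78 °C, Grignard not in excess when 6 enters) and anti over syn (magnesium counter-ion with silyl trapping). Acidic work-up cleaves the TMS ether of 9 to give 10.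

Step 4
Reactants: 10 (4S)-4-benzyl-3-[(2R,4E)-5-(3,4-dimethoxyphenyl)-2-[(S)-hydroxy(4-methoxyphenyl)methyl]pent-4-enoyl]-1,3-oxazolidin-2-one
Product: 11 (1S,2S)-2-[(E)-3-(3,4-dimethoxyphenyl)prop-2-enyl]-1-(4-methoxyphenyl)propane-1,3-diol
Conditions: LiBH4, MeOH (1 equiv), THF, 0 °C
Reagents that add atoms: none
Why: Reductive cleavage of the N-acyl oxazolidinone by hydride attack at the exocyclic carbonyl should give the 1,3-diol and the recoverable auxiliary without affecting either stereocentre or the styrene.

Step 5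
Reactants: 12 (E)-but-2-enal
Product: 14 (Z)-2-bromobut-2-enal, via 2,3-dibromobutanal 13 (not isolated)
Conditions: Br2, CH2Cl2, 0 °C; then Et3N, 0 °C → rt
Reagents that add atoms: bromine, BrBr
Why: Bromine addition followed by E1cB dehydrobromination should give the α-bromoenal as the thermodynamically preferred (Z)-isomer, with methyl trans to the formyl group.

Step 6
Reactants: 14 (Z)-2-bromobut-2-enal
Product: 15 (Z)-2-bromobut-2-en-1-ol
Conditions: NaBH4, CeCl3·7H2O, MeOH, 0 °C
Reagents that add atoms: none
Why: Luche reduction should reduce the aldehyde 1,2-selectively and leave the vinyl bromide and the alkene geometry intact.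

Step 7
Reactants: 15 (Z)-2-bromobut-2-en-1-ol
Product: 16 [(Z)-2-bromobut-2-enoxy](tert-butyl)dimethylsilane
Conditions: TBSCl, imidazole, DMF, rt
Reagents that add atoms: tert-butyldimethylsilyl chloride, CC(C)(C)[Si](C)(C)Cl
Why: Silyl ether formation protects the primary allylic alcohol for the organolithium and esterification steps and is removable later with fluoride under near-neutral conditions.

Step 8
Reactants: 16 [(Z)-2-bromobut-2-enoxy](tert-butyl)dimethylsilane
Product: 18 (Z)-2-[(tert-butyldimethylsilyloxy)methyl]but-2-enoic acid, via vinyllithium 17 (not isolated)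
Conditions: t-BuLi (2.1 equiv), Et2O, −78 °C; CO2, −78 → 0 °C; cold 1 M HCl to pH 3–4
Reagents that add atoms: carbon dioxide, O=C=O
Why: Bromine–lithium exchange at −78 °C proceeds with retention of alkene geometry and carboxylation of the vinyllithium should place the carboxyl group where bromine was, cis to the methyl group, which is the (Z)-acid.

Step 9
Reactants: 11 (1S,2S)-2-[(E)-3-(3,4-dimethoxyphenyl)prop-2-enyl]-1-(4-methoxyphenyl)propane-1,3-diol; 18 (Z)-2-[(tert-butyldimethylsilyloxy)methyl]but-2-enoic acid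
Product: 20 [(2S,4E)-5-(3,4-dimethoxyphenyl)-2-[(S)-hydroxy(4-methoxyphenyl)methyl]pent-4-enyl] (Z)-2-[(tert-butyldimethylsilyloxy)methyl]but-2-enoate, via mixed anhydride 19 (not isolated)
Conditions: 18, 2,4,6-trichlorobenzoyl chloride, Et3N, toluene, rt; then 11, DMAP (0.2 equiv), 0 °C
Reagents that add atoms: none
Why: Yamaguchi esterification should acylate the unhindered primary hydroxyl in preference to the α-branched secondary benzylic one, and low temperature with substoichiometric DMAP should preserve the (Z)-geometry of the acid.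

Step 10
Reactants: 20 [(2S,4E)-5-(3,4-dimethoxyphenyl)-2-[(S)-hydroxy(4-methoxyphenyl)methyl]pent-4-enyl] (Z)-2-[(tert-butyldimethylsilyloxy)methyl]but-2-enoate
Product: 21 [(2S,4E)-5-(3,4-dimethoxyphenyl)-2-[(S)-hydroxy(4-methoxyphenyl)methyl]pent-4-enyl] (Z)-2-(hydroxymethyl)but-2-enoate
Conditions: HF·pyridine, pyridine, THF, 0 °C → rt
Reagents that add atoms: none
Why: Fluoride-mediated desilylation buffered with pyridine should free the primary allylic alcohol without acyl migration, alkene isomerisation or ionisation of the 4-methoxybenzylic alcohol.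

Compound list
1 | (S)-4-benzyl-1,3-oxazolidin-2-one | O=C1N[C@@H](Cc2ccccc2)CO1 | starting material
2 | acryloyl chloride | C=CC(=O)Cl | starting material
3 | (S)-3-acryloyl-4-benzyl-1,3-oxazolidin-2-one | C=CC(=O)N1[C@@H](Cc2ccccc2)COC1=O | intermediate
4 | (E)-3-(3,4-dimethoxyphenyl)prop-2-enoic acid | COc1ccc(/C=C/C(=O)O)cc1OC | starting material
5 | 4-[(E)-2-iodoethenyl]-1,2-dimethoxybenzene | COc1ccc(/C=C/I)cc1OC | intermediate
6 | 4-methoxybenzaldehyde | COc1ccc(C=O)cc1 | starting material
7 | (E)-2-(3,4-dimethoxyphenyl)ethenylmagnesium chloride | COc1ccc(/C=C/[Mg]Cl)cc1OC | intermediate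
8 | chloromagnesium (Z)-enolate of (S)-4-benzyl-3-[(E)-5-(3,4-dimethoxyphenyl)pent-4-enoyl]-1,3-oxazolidin-2-one | Cl[Mg]O/C(=C\C/C=C/c1ccc(OC)c(OC)c1)N1C(=O)OC[C@@H]1Cc1ccccc1 | intermediate
9 | (4S)-4-benzyl-3-[(2R,4E)-5-(3,4-dimethoxyphenyl)-2-[(S)-(4-methoxyphenyl)(trimethylsilyloxy)methyl]pent-4-enoyl]-1,3-oxazolidin-2-one | O=C1OC[C@H](Cc2ccccc2)N1C(=O)[C@H](C/C=C/c1ccc(OC)c(OC)c1)[C@H](O[Si](C)(C)C)c1ccc(OC)cc1 | intermediate
10 | (4S)-4-benzyl-3-[(2R,4E)-5-(3,4-dimethoxyphenyl)-2-[(S)-hydroxy(4-methoxyphenyl)methyl]pent-4-enoyl]-1,3-oxazolidin-2-one | O=C1OC[C@H](Cc2ccccc2)N1C(=O)[C@H](C/C=C/c1ccc(OC)c(OC)c1)[C@H](O)c1ccc(OC)cc1 | intermediate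
11 | (1S,2S)-2-[(E)-3-(3,4-dimethoxyphenyl)prop-2-enyl]-1-(4-methoxyphenyl)propane-1,3-diol | OC[C@H](C/C=C/c1ccc(OC)c(OC)c1)[C@H](O)c1ccc(OC)cc1 | intermediate
12 | (E)-but-2-enal | C/C=C/C=O | starting material
13 | 2,3-dibromobutanal | CC(Br)C(Br)C=O | intermediate
14 | (Z)-2-bromobut-2-enal | C/C=C(\Br)C=O | intermediate
15 | (Z)-2-bromobut-2-en-1-ol | C/C=C(\Br)CO | intermediate
16 | [(Z)-2-bromobut-2-enoxy](tert-butyl)dimethylsilane | C/C=C(\Br)CO[Si](C)(C)C(C)(C)C | intermediate
17 | [(E)-1-(tert-butyldimethylsilyloxy)but-2-en-2-yl]lithium | C/C=C(\[Li])CO[Si](C)(C)C(C)(C)C | intermediate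
18 | (Z)-2-[(tert-butyldimethylsilyloxy)methyl]but-2-enoic acid | C/C=C(/CO[Si](C)(C)C(C)(C)C)C(=O)O | intermediate
19 | (Z)-2-[(tert-butyldimethylsilyloxy)methyl]but-2-enoic 2,4,6-trichlorobenzoic anhydride | C/C=C(/CO[Si](C)(C)C(C)(C)C)C(=O)OC(=O)c1c(Cl)cc(Cl)cc1Cl | intermediate
20 | [(2S,4E)-5-(3,4-dimethoxyphenyl)-2-[(S)-hydroxy(4-methoxyphenyl)methyl]pent-4-enyl] (Z)-2-[(tert-butyldimethylsilyloxy)methyl]but-2-enoate | C/C=C(/CO[Si](C)(C)C(C)(C)C)C(=O)OC[C@H](C/C=C/c1ccc(OC)c(OC)c1)[C@H](O)c1ccc(OC)cc1 | intermediate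
21 | [(2S,4E)-5-(3,4-dimethoxyphenyl)-2-[(S)-hydroxy(4-methoxyphenyl)methyl]pent-4-enyl] (Z)-2-(hydroxymethyl)but-2-enoate | C/C=C(/CO)C(=O)OC[C@H](C/C=C/c1ccc(OC)c(OC)c1)[C@H](O)c1ccc(OC)cc1 | target

Total step count: 10 (steps 1–10).
Longest linear sequence: 6 steps (steps 5, 6, 7, 8, 9, 10).

Steps most likely to fail

1. Step 3 (bears the label). What may go wrong: Michael addition of the magnesium enolate to acryloyl imide that has not yet reacted (oligomerisation); 1,2-addition of residual Grignard reagent to the aldehyde; or erosion of anti and facial selectivity because retro-aldol equilibration and silylation behave differently in THF in the presence of copper salts. Fallback (known chemistry only): setting out from 1, N-acylation with pent-4-enoyl chloride (n-BuLi, THF, −78 °C) should give (S)-4-benzyl-3-(pent-4-enoyl)-1,3-oxazolidin-2-one F1. Cross-metathesis of F1 with 3,4-dimethoxystyrene (second-generation Ru benzylidene catalyst, CH2Cl2, 40 °C) should give (S)-4-benzyl-3-[(E)-5-(3,4-dimethoxyphenyl)pent-4-enoyl]-1,3-oxazolidin-2-one F2. The magnesium chloride-catalysed anti-aldol of F2 with 6 (MgCl2 10 mol%, Et3N, TMSCl, EtOAc, rt) should give TMS ether 9, and after the acidic work-up of step 3 the route is rejoined at 10.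

2. Step 9. What may go wrong: Z to E isomerisation of the activated acid through reversible conjugate addition of DMAP, and competing acylation of the secondary benzylic hydroxyl. Fallback: setting out from 10, silylation of the secondary hydroxyl (TESOTf, 2,6-lutidine, CH2Cl2, −78 °C) should give (4S)-4-benzyl-3-[(2R,4E)-5-(3,4-dimethoxyphenyl)-2-[(S)-(4-methoxyphenyl)(triethylsilyloxy)methyl]pent-4-enoyl]-1,3-oxazolidin-2-one F3. LiBH4 reduction (THF, MeOH, 0 °C) should give (2S,4E)-5-(3,4-dimethoxyphenyl)-2-[(S)-(4-methoxyphenyl)(triethylsilyloxy)methyl]pent-4-en-1-ol F4, in which only the primary hydroxyl is free. Mitsunobu esterification with 18 (PPh3, DIAD, THF, 0 °C), which activates the alcohol and not the acid, should give the bis-silyl ester [(2S,4E)-5-(3,4-dimethoxyphenyl)-2-[(S)-(4-methoxyphenyl)(triethylsilyloxy)methyl]pent-4-enyl] (Z)-2-[(tert-butyldimethylsilyloxy)methyl]but-2-enoate F5. HF·pyridine/pyridine in THF should then remove both silyl groups, and the route is rejoined at the target 21.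

3. Step 8. What may go wrong: O to C silyl migration or β-elimination of silanolate at the vinyllithium stage, and partial loss of alkene geometry if the temperature rises before carboxylation. Fallback: setting out from 16, palladium-catalysed methoxycarbonylation (Pd(PPh3)2Cl2, CO 1 atm, MeOH, Et3N, DMF, 60 °C) should give methyl (Z)-2-[(tert-butyldimethylsilyloxy)methyl]but-2-enoate F6 with retention of geometry and without any organolithium. Saponification (LiOH, THF/H2O, rt) and careful acidification should give 18, where the route is rejoined.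

Further compounds
F1 | step 3 | (S)-4-benzyl-3-(pent-4-enoyl)-1,3-oxazolidin-2-one | C=CCCC(=O)N1[C@@H](Cc2ccccc2)COC1=O
F2 | step 3 | (S)-4-benzyl-3-[(E)-5-(3,4-dimethoxyphenyl)pent-4-enoyl]-1,3-oxazolidin-2-one | COc1ccc(/C=C/CCC(=O)N2[C@@H](Cc3ccccc3)COC2=O)cc1OC
F3 | step 9 | (4S)-4-benzyl-3-[(2R,4E)-5-(3,4-dimethoxyphenyl)-2-[(S)-(4-methoxyphenyl)(triethylsilyloxy)methyl]pent-4-enoyl]-1,3-oxazolidin-2-one | O=C1OC[C@H](Cc2ccccc2)N1C(=O)[C@H](C/C=C/c1ccc(OC)c(OC)c1)[C@H](O[Si](CC)(CC)CC)c1ccc(OC)cc1
F4 | step 9 | (2S,4E)-5-(3,4-dimethoxyphenyl)-2-[(S)-(4-methoxyphenyl)(triethylsilyloxy)methyl]pent-4-en-1-ol | OC[C@H](C/C=C/c1ccc(OC)c(OC)c1)[C@H](O[Si](CC)(CC)CC)c1ccc(OC)cc1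
F5 | step 9 | [(2S,4E)-5-(3,4-dimethoxyphenyl)-2-[(S)-(4-methoxyphenyl)(triethylsilyloxy)methyl]pent-4-enyl] (Z)-2-[(tert-butyldimethylsilyloxy)methyl]but-2-enoate | C/C=C(/CO[Si](C)(C)C(C)(C)C)C(=O)OC[C@H](C/C=C/c1ccc(OC)c(OC)c1)[C@H](O[Si](CC)(CC)CC)c1ccc(OC)cc1
F6 | step 8 | methyl (Z)-2-[(tert-butyldimethylsilyloxy)methyl]but-2-enoate | C/C=C(/CO[Si](C)(C)C(C)(C)C)C(=O)OC
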